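## Retrosynthetic overview

1. Aspergichromone A (28) ⇐ hydrogenolysis of its tri-O-benzyl ether 27 (the three phenols of the benzophenone-derived half).
2. Key disconnection: retro-[4+2] through the benzo-fused 7-oxabicyclo[2.2.1]heptane (bridging O, bridgehead CH, bridgehead C bearing the 2,6-dioxyaryl group). The bonds cut are C2–CH(O) and C3–C(Ar)(O), where C2/C3 are the ring-fusion CH–CH of the cyclopenta[b]chromen-9-one. This gives 1-aryl isobenzofuran 25 and chromone-fused cyclopentadiene 26, whose only stereocentre is the tertiary α-hydroxy ester carbon C1.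
3. Both partners are transient and are unveiled in the same flask: 25 by dehydration of keto alcohol 12, 26 by sulfoxide syn-elimination from 24. One operation closes the oxa-bridged bicycle and sets four contiguous stereocentres from C1 alone.
4. 24 ⇐ chromone closure of 2-aroylcyclopentanone 21 ⇐ Dieckmann closure/dianion sulfenylation of 19 ⇐ Cu-box Mukaiyama aldol of enolsilane 17 with dimethyl 2-oxoglutarate 18 (sets C1). 12 ⇐ aryllithium 11 + phthalide 9 ⇐ Pd-catalysed C–H lactonisation of benzoic acid 3.
5. Order of ring formation: γ-lactone (phthalide) → cyclopentanone → pyranone → in the key step the furan of the isobenzofuran, then the tetrahydrofuran and six-membered carbocycle of the oxa-bridged bicycle.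

Key step: step 14

Remark on the chemistry: the (S,S)-t-Bu-box copper catalyst of step 10 is assumed to give the (S)-carbinol by analogy with pyruvate additions; if the sense is opposite for this substrate, the (R,R)-ligand is used. Compound 12 is drawn as the open keto alcohol, which equilibrates with its cyclic hemiketal. Cyclopenta[b]chromene numbering is used throughout (C1 carbinol, C2, C3, C3a, O4, C9 carbonyl, C9a).

## Route

Step 1
Reactants: 1 1-bromo-2,5-dimethoxy-4-methylbenzene
Product: 3 2,5-dimethoxy-4-methylbenzoic acid, via aryllithium 2 (not isolated)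
Conditions: n-BuLi, THF, −78 °C; CO2 (g), −78 °C → rt; 1 M HCl
Reagents that add atoms: carbon dioxide, O=C=O
Why: Bromine–lithium exchange is faster than ortho-deprotonation at −78 °C and the aryllithium is carboxylated at the former C–Br carbon (halogen–metal exchange/carboxylation).

Step 2
Reactants: 3 2,5-dimethoxy-4-methylbenzoic acid
Product: 5 4,7-dimethoxy-5-methylisobenzofuran-1(3H)-one, via bromomethyl acid 4 (not isolated)
Conditions: Pd(OAc)2 (10 mol %), K2HPO4 (3 equiv), CH2Br2, 140 °C, sealed tube
Reagents that add atoms: dibromomethane, BrCBr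
Why: Carboxylate-directed Pd(II) ortho-C–H alkylation with CH2Br2 followed by intramolecular SN2 lactonisation (known benzoic acid → phthalide reaction); the acid has a single ortho C–H, so the CH2 can only enter next to the methoxy group that is flanked by the methyl group.

Step 3
Reactants: 5 4,7-dimethoxy-5-methylisobenzofuran-1(3H)-one
Product: 6 4,7-dihydroxy-5-methylisobenzofuran-1(3H)-one
Conditions: BBr3 (3 equiv), CH2Cl2, −78 → 0 °C; H2O
Reagents that add atoms: none
Why: Lewis-acid cleavage of both aryl methyl ethers by BBr3, which the phthalide lactone tolerates at low temperature.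

Step 4
Reactants: 6 4,7-dihydroxy-5-methylisobenzofuran-1(3H)-one; 7 4-bromo-2-methylbutan-2-ol
Product: 8 7-hydroxy-4-(3-hydroxy-3-methylbutoxy)-5-methylisobenzofuran-1(3H)-one
Conditions: 7 (1.3 equiv), K2CO3 (2.5 equiv), DMF, 50 °C
Reagents that add atoms: none
Why: Williamson etherification in which O4 should react selectively, because the 7-phenoxide is delocalised into the lactone carbonyl (vinylogous carboxylate) and is the poorer nucleophile, as in gentisate-type 2,5-dihydroxy carbonyl arenes.

Step 5
Reactants: 8 7-hydroxy-4-(3-hydroxy-3-methylbutoxy)-5-methylisobenzofuran-1(3H)-one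
Product: 9 7-(benzyloxy)-4-(3-hydroxy-3-methylbutoxy)-5-methylisobenzofuran-1(3H)-one
Conditions: BnBr (1.2 equiv), K2CO3, DMF, 60 °C
Reagents that add atoms: benzyl bromide, BrCc1ccccc1
Why: Williamson benzylation of the only remaining phenol; the tertiary alcohol is not alkylated under carbonate conditions.

Step 6
Reactants: 9 7-(benzyloxy)-4-(3-hydroxy-3-methylbutoxy)-5-methylisobenzofuran-1(3H)-one; 10 1,3-bis(benzyloxy)benzene
Product: 12 [2,6-bis(benzyloxy)phenyl][2-(benzyloxy)-6-(hydroxymethyl)-5-(3-hydroxy-3-methylbutoxy)-4-methylphenyl]methanone, via aryllithium 11 (not isolated)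
Conditions: 10 (2.4 equiv), n-BuLi (2.2 equiv), THF, 0 °C, 2 h; then 9, −78 → 0 °C; aq NH4Cl
Reagents that add atoms: none
Why: Directed ortho-lithiation at C2 between the two benzyloxy groups, then addition of the aryllithium to the lactone carbonyl; the lithium hemiketal and the tetra-ortho-substituted ketone resist a second addition, and the first equivalent of 11 is consumed by the tertiary OH.

Step 7
Reactants: 13 3,5-dihydroxybenzyl alcohol
Product: 14 1,3-bis(methoxymethoxy)-5-[(methoxymethoxy)methyl]benzene
Conditions: MOMCl (3.6 equiv), iPr2NEt (4 equiv), CH2Cl2, 0 °C → rt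
Reagents that add atoms: chloromethyl methyl ether, COCCl
Why: Exhaustive O-alkylation with MOMCl gives base-stable acetals that also serve as ortho-directing groups for the next step.

Step 8
Reactants: 14 1,3-bis(methoxymethoxy)-5-[(methoxymethoxy)methyl]benzene
Product: 16 1-{2,6-bis(methoxymethoxy)-4-[(methoxymethoxy)methyl]phenyl}ethan-1-one, via aryllithium 15 (not isolated)
Conditions: n-BuLi (1.1 equiv), THF, 0 °C, 1 h; N-methoxy-N-methylacetamide, −78 → 0 °C; aq NH4Cl
Reagents that add atoms: N-methoxy-N-methylacetamide, CC(=O)N(C)OC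
Why: Directed ortho-metalation at the position flanked by both OMOM groups, then Weinreb acylation, whose stable chelated adduct prevents over-addition.

Step 9
Reactants: 16 1-{2,6-bis(methoxymethoxy)-4-[(methoxymethoxy)methyl]phenyl}ethan-1-one
Product: 17 ({1-[2,6-bis(methoxymethoxy)-4-(methoxymethoxymethyl)phenyl]ethenyl}oxy)trimethylsilane
Conditions: LiHMDS (1.1 equiv), THF, −78 °C; TMSCl; non-aqueous work-up
Reagents that add atoms: chlorotrimethylsilane, C[Si](C)(C)Cl
Why: Kinetic enolisation of the methyl ketone and O-silylation of the lithium enolate give the enolsilane needed for the Mukaiyama aldol.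

Step 10
Reactants: 17 ({1-[2,6-bis(methoxymethoxy)-4-(methoxymethoxymethyl)phenyl]ethenyl}oxy)trimethylsilane; 18 dimethyl 2-oxopentanedioate
Product: 19 dimethyl (2S)-2-{2-[2,6-bis(methoxymethoxy)-4-(methoxymethoxymethyl)phenyl]-2-oxoethyl}-2-(trimethylsilyloxy)pentanedioate
Conditions: [Cu((S,S)-t-Bu-box)](OTf)2 (10 mol %), THF, −78 → −40 °C; neutral work-up (TMS ether retained)
Reagents that add atoms: none
Why: Evans-type Cu(II)-bisoxazoline Mukaiyama aldol to a bidentate α-keto ester, in which the square-planar five-membered chelate of 18 exposes one ketone face to the enolsilane and sets the only stereocentre of the dienophile half as (S) (sense as assumed in the remark), silyl transfer giving the tertiary TMS ether directly.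

Step 11
Reactants: 19 dimethyl (2S)-2-{2-[2,6-bis(methoxymethoxy)-4-(methoxymethoxymethyl)phenyl]-2-oxoethyl}-2-(trimethylsilyloxy)pentanedioate
Product: 21 methyl (1S)-2-[2,6-bis(methoxymethoxy)-4-(methoxymethoxymethyl)benzoyl]-3-oxo-4-(phenylsulfanyl)-1-(trimethylsilyloxy)cyclopentane-1-carboxylate, via β-diketone 20 (not isolated)
Conditions: LDA (3.5 equiv), THF, −78 → 0 °C; then PhSSPh (1.1 equiv), −78 → −20 °C; aq NH4Cl
Reagents that add atoms: diphenyl disulfide, c1ccc(SSc2ccccc2)cc1
Why: Intramolecular Claisen (Dieckmann-type, 5-exo-trig) condensation of the ketone enolate on the distal ester gives the 2-aroylcyclopentanone, whose β-diketone dianion is sulfenylated at the more reactive ring α'-carbanion; the TMS ether blocks retro-aldol cleavage and the quaternary C1 has no acidic hydrogen.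

Step 12
Reactants: 21 methyl (1S)-2-[2,6-bis(methoxymethoxy)-4-(methoxymethoxymethyl)benzoyl]-3-oxo-4-(phenylsulfanyl)-1-(trimethylsilyloxy)cyclopentane-1-carboxylate
Product: 23 methyl (1S)-1,8-dihydroxy-6-(hydroxymethyl)-9-oxo-3-(phenylsulfanyl)-1,2,3,9-tetrahydrocyclopenta[b]chromene-1-carboxylate, via triol diketone 22 (not isolated)
Conditions: 3 M HCl in MeOH, 40 °C
Reagents that add atoms: none
Why: Acidic methanolysis removes the TMS and the three MOM groups, and the liberated o-hydroxyaryl 1,3-diketone cyclodehydrates to the chromone (classical 1,3-diketone → chromone closure by addition of the phenol to the ring ketone and loss of water); C1 can neither ionise nor epimerise.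

Step 13
Reactants: 23 methyl (1S)-1,8-dihydroxy-6-(hydroxymethyl)-9-oxo-3-(phenylsulfanyl)-1,2,3,9-tetrahydrocyclopenta[b]chromene-1-carboxylate
Product: 24 methyl (1S)-1,8-dihydroxy-6-(hydroxymethyl)-9-oxo-3-(phenylsulfinyl)-1,2,3,9-tetrahydrocyclopenta[b]chromene-1-carboxylate
Conditions: mCPBA (1.0 equiv), CH2Cl2, −78 → −30 °C
Reagents that add atoms: 3-chloroperoxybenzoic acid, OOC(=O)c1cccc(Cl)c1
Why: Electrophilic S-oxidation of the sulfide is much faster than oxidation of the chelated phenol or the chromone and should stop at the sulfoxide with one equivalent at low temperature.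

Step 14
Reactants: 12 [2,6-bis(benzyloxy)phenyl][2-(benzyloxy)-6-(hydroxymethyl)-5-(3-hydroxy-3-methylbutoxy)-4-methylphenyl]methanone; 24 methyl (1S)-1,8-dihydroxy-6-(hydroxymethyl)-9-oxo-3-(phenylsulfinyl)-1,2,3,9-tetrahydrocyclopenta[b]chromene-1-carboxylate
Product: 27 tri-O-benzyl aspergichromone A, via isobenzofuran 25 (not isolated), via dienophile 26 (not isolated)
Conditions: 12 (1.5 equiv), AcOH (20 mol %), PhMe (0.02 M), 100 °C, Ar, dark
Reagents that add atoms: none
Why: Acid-catalysed cyclodehydration of 12 through its hemiketal gives the 1-aryl isobenzofuran 25 while thermal syn-elimination of PhSOH from 24 (the only β-hydrogens are on C2) unveils the cyclopentadiene-fused chromone 26, and the two transient partners combine in an intermolecular [4+2] cycloaddition. The closest known reaction types are the in situ generation of 1-arylisobenzofurans from o-aroylbenzyl alcohols with trapping by cyclic alkenes, and sulfoxide thermolysis to conjugated dienes. The cycloaddition closes the 7-oxabicyclo[2.2.1]heptene in one concerted suprafacial event, forming the bonds C2–CH(O) and C3–C(Ar)(O) and with them both the tetrahydrofuran and the six-membered carbocycle. The four new stereocentres (two bridgeheads, two ring-fusion CH) are controlled by C1 of 26: the diene should add to the cyclopentene face that carries OH (anti to the larger CO2Me) and in the exo mode, both favoured by an O–H···O hydrogen bond from the C1 hydroxyl to the furan oxygen and by the reversibility of isobenzofuran cycloadditions at 100 °C, which funnels material to the exo adduct. Regioselectivity needs the unsubstituted, more nucleophilic C3 of 25 to bond to C2 of 26 (the δ-terminus of the dienone) and the aryl-bearing C1 of 25 to bond to C3 of 26, away from the quaternary centre, so steric and electronic preferences coincide. Self-dimerisation of 26 should be outpaced because 25, used in excess, is by far the more reactive diene.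

Step 15
Reactants: 27 tri-O-benzyl aspergichromone A
Product: 28 aspergichromone A
Conditions: H2 (1 atm), 10 % Pd/C, EtOAc, rt
Reagents that add atoms: none
Why: Hydrogenolysis of the three aryl benzyl ethers is expected to be faster than cleavage of the hindered bridging benzylic C–O bonds or of the benzylic CH2OH under neutral conditions, and it touches no stereocentre.

## Compound list

1 | 1-bromo-2,5-dimethoxy-4-methylbenzene | COc1cc(C)c(OC)cc1Br | starting material
2 | (2,5-dimethoxy-4-methylphenyl)lithium, formed in situ | COc1cc(C)c(OC)cc1[Li] | intermediate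
3 | 2,5-dimethoxy-4-methylbenzoic acid | COc1cc(C)c(OC)cc1C(=O)O | intermediate
4 | 2-(bromomethyl)-3,6-dimethoxy-4-methylbenzoic acid, formed in situ as its potassium salt | COc1cc(C)c(OC)c(CBr)c1C(=O)O | intermediate
5 | 4,7-dimethoxy-5-methylisobenzofuran-1(3H)-one | COc1cc(C)c(OC)c2COC(=O)c12 | intermediate
6 | 4,7-dihydroxy-5-methylisobenzofuran-1(3H)-one | Cc1cc(O)c2C(=O)OCc2c1O | intermediate
7 | 4-bromo-2-methylbutan-2-ol | CC(C)(O)CCBr | starting material
8 | 7-hydroxy-4-(3-hydroxy-3-methylbutoxy)-5-methylisobenzofuran-1(3H)-one | Cc1cc(O)c2C(=O)OCc2c1OCCC(C)(C)O | intermediate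
9 | 7-(benzyloxy)-4-(3-hydroxy-3-methylbutoxy)-5-methylisobenzofuran-1(3H)-one | Cc1cc(OCc3ccccc3)c2C(=O)OCc2c1OCCC(C)(C)O | intermediate
10 | 1,3-bis(benzyloxy)benzene | c1ccc(COc2cccc(OCc3ccccc3)c2)cc1 | starting material
11 | [2,6-bis(benzyloxy)phenyl]lithium, formed in situ | [Li]c1c(OCc2ccccc2)cccc1OCc1ccccc1 | intermediate
12 | [2,6-bis(benzyloxy)phenyl][2-(benzyloxy)-6-(hydroxymethyl)-5-(3-hydroxy-3-methylbutoxy)-4-methylphenyl]methanone (open form of the cyclic hemiketal) | O=C(c1c(OCc2ccccc2)cccc1OCc1ccccc1)c1c(OCc2ccccc2)cc(C)c(OCCC(C)(C)O)c1CO | intermediate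
13 | 3,5-dihydroxybenzyl alcohol | OCc1cc(O)cc(O)c1 | starting material
14 | 1,3-bis(methoxymethoxy)-5-[(methoxymethoxy)methyl]benzene | COCOCc1cc(OCOC)cc(OCOC)c1 | intermediate
15 | {2,6-bis(methoxymethoxy)-4-[(methoxymethoxy)methyl]phenyl}lithium, formed in situ | [Li]c1c(OCOC)cc(COCOC)cc1OCOC | intermediate
16 | 1-{2,6-bis(methoxymethoxy)-4-[(methoxymethoxy)methyl]phenyl}ethan-1-one | CC(=O)c1c(OCOC)cc(COCOC)cc1OCOC | intermediate
17 | ({1-[2,6-bis(methoxymethoxy)-4-(methoxymethoxymethyl)phenyl]ethenyl}oxy)trimethylsilane | C=C(O[Si](C)(C)C)c1c(OCOC)cc(COCOC)cc1OCOC | intermediate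
18 | dimethyl 2-oxopentanedioate (dimethyl 2-oxoglutarate) | COC(=O)CCC(=O)C(=O)OC | starting material
19 | dimethyl (2S)-2-{2-[2,6-bis(methoxymethoxy)-4-(methoxymethoxymethyl)phenyl]-2-oxoethyl}-2-(trimethylsilyloxy)pentanedioate | COC(=O)[C@@](CCC(=O)OC)(O[Si](C)(C)C)CC(=O)c1c(OCOC)cc(COCOC)cc1OCOC | intermediate
20 | methyl (1S)-2-[2,6-bis(methoxymethoxy)-4-(methoxymethoxymethyl)benzoyl]-3-oxo-1-(trimethylsilyloxy)cyclopentane-1-carboxylate, formed in situ as its enolate (C2 not defined) | COC(=O)[C@@]1(O[Si](C)(C)C)C(C(=O)c2c(OCOC)cc(COCOC)cc2OCOC)C(=O)CC1 | intermediate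
21 | methyl (1S)-2-[2,6-bis(methoxymethoxy)-4-(methoxymethoxymethyl)benzoyl]-3-oxo-4-(phenylsulfanyl)-1-(trimethylsilyloxy)cyclopentane-1-carboxylate (C1 S; mixture at C2/C4 and of enol tautomers) | COC(=O)[C@@]1(O[Si](C)(C)C)C(C(=O)c2c(OCOC)cc(COCOC)cc2OCOC)C(=O)C(Sc2ccccc2)C1 | intermediate
22 | methyl (1S)-2-[2,6-dihydroxy-4-(hydroxymethyl)benzoyl]-1-hydroxy-3-oxo-4-(phenylsulfanyl)cyclopentane-1-carboxylate, formed in situ | COC(=O)[C@@]1(O)C(C(=O)c2c(O)cc(CO)cc2O)C(=O)C(Sc2ccccc2)C1 | intermediate
23 | methyl (1S)-1,8-dihydroxy-6-(hydroxymethyl)-9-oxo-3-(phenylsulfanyl)-1,2,3,9-tetrahydrocyclopenta[b]chromene-1-carboxylate (C1 S; mixture at C3) | COC(=O)[C@@]1(O)c2c(oc3cc(CO)cc(O)c3c2=O)C(Sc2ccccc2)C1 | intermediate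
24 | methyl (1S)-1,8-dihydroxy-6-(hydroxymethyl)-9-oxo-3-(phenylsulfinyl)-1,2,3,9-tetrahydrocyclopenta[b]chromene-1-carboxylate (C1 S; mixture at C3 and S) | COC(=O)[C@@]1(O)c2c(oc3cc(CO)cc(O)c3c2=O)C(S(=O)c2ccccc2)C1 | intermediate
25 | 7-(benzyloxy)-1-[2,6-bis(benzyloxy)phenyl]-4-(3-hydroxy-3-methylbutoxy)-5-methylisobenzofuran, formed in situ | Cc1cc(OCc2ccccc2)c2c(-c3c(OCc4ccccc4)cccc3OCc3ccccc3)occ2c1OCCC(C)(C)O | intermediate
26 | methyl (1S)-1,8-dihydroxy-6-(hydroxymethyl)-9-oxo-1,9-dihydrocyclopenta[b]chromene-1-carboxylate, formed in situ | COC(=O)[C@@]1(O)c2c(oc3cc(CO)cc(O)c3c2=O)C=C1 | intermediate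
27 | tri-O-benzyl aspergichromone A: the target with benzyl ethers on the two phenols of the 2,6-dihydroxyphenyl ring and on the phenol of the benzo ring of the oxa-bridged unit; exo cycloadduct (cyclopentane cis-fused syn to the oxygen bridge, ring-fusion hydrogens endo), C1 (S) with OH syn to the oxygen bridge, aryl-bearing bridgehead bonded to C3 | COC(=O)[C@@]1(O)c2c(oc3cc(CO)cc(O)c3c2=O)[C@H]2[C@@H]1[C@H]1O[C@]2(c2c(OCc3ccccc3)cccc2OCc2ccccc2)c2c(OCc3ccccc3)cc(C)c(OCCC(C)(C)O)c21 | intermediate
28 | aspergichromone A (same relative and absolute configuration as 27, all phenols free) | COC(=O)[C@@]1(O)c2c(oc3cc(CO)cc(O)c3c2=O)[C@H]2[C@@H]1[C@H]1O[C@]2(c2c(O)cccc2O)c2c(O)cc(C)c(OCCC(C)(C)O)c21 | target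

## Step count and risk

Total step count: 15 (steps 1–6 build 12; steps 7–13 build 24; steps 14–15 join and deprotect).
Longest linear sequence: 9 steps (13 → 28 through steps 7–15).

Steps most likely to fail, in order:

Step 14. The two unmasking reactions need not run at matched rates at 100 °C. The isobenzofuran may then oligomerise or be intercepted by benzenesulfenic acid, or the dienophile may self-dimerise, before the cross-cycloaddition; exo and facial control could also erode at this temperature. The fallback decouples the two events and generates the dienophile cold by selenoxide chemistry; it sets out from 19 and comes back at 27. Compound 19 is taken through the Dieckmann/dianion sequence of step 11 with PhSeBr as electrophile to give methyl (1S)-2-[2,6-bis(methoxymethoxy)-4-(methoxymethoxymethyl)benzoyl]-3-oxo-4-(phenylselanyl)-1-(trimethylsilyloxy)cyclopentane-1-carboxylate F1. HCl/MeOH as in step 12 passes through the deprotected seleno diketone F2 and gives methyl (1S)-1,8-dihydroxy-6-(hydroxymethyl)-9-oxo-3-(phenylselanyl)-1,2,3,9-tetrahydrocyclopenta[b]chromene-1-carboxylate F3. mCPBA (1.0 equiv, CH2Cl2, −78 °C) gives the corresponding selenoxide F4. This cold solution is added to 25 that has been pre-formed from 12 (AcOH cat., CH2Cl2, rt) and buffered with iPr2NH. On warming to 0 °C, F4 should undergo syn-elimination to 26, which is trapped at once by the excess 25 to give 27.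

Step 11. β-Elimination of silanolate or retro-aldol cleavage may occur from the ketone enolate before ring closure; the dianion may form incompletely; or sulfenylation may occur at the central carbon of the diketone. The fallback introduces sulfur only after the chromone is in place, by lateral γ-lithiation; it sets out from 19 and comes back at 23. LiHMDS alone effects the Dieckmann closure and 20 is isolated. HCl/MeOH gives, through methyl (1S)-2-[2,6-dihydroxy-4-(hydroxymethyl)benzoyl]-1-hydroxy-3-oxocyclopentane-1-carboxylate F5, the saturated tricycle methyl (1S)-1,8-dihydroxy-6-(hydroxymethyl)-9-oxo-1,2,3,9-tetrahydrocyclopenta[b]chromene-1-carboxylate F6. TESOTf/2,6-lutidine gives its tris(triethylsilyl) ether F7. LDA (THF, −78 °C) deprotonates the γ-CH2 (C3) of the 2-alkylchromone and PhSSPh gives the 3-phenylsulfanyl tris(triethylsilyl) ether F8. HCl/MeOH removes the silyl groups and returns 23.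

Step 15. The strained dibenzylic C–O bridge may open by hydrogenolysis, or the benzylic CH2OH may be reduced, in competition with cleavage of the two hindered benzyl ethers; debenzylation may also stall through catalyst poisoning by sulfur traces from step 14. The fallback moves the deprotection before the cycloaddition; it sets out from 12 and comes back at 28. Compound 12 is debenzylated (H2, Pd/C, EtOAc) to (2,6-dihydroxyphenyl)[2-hydroxy-6-(hydroxymethyl)-5-(3-hydroxy-3-methylbutoxy)-4-methylphenyl]methanone F9, in which the hydrogen-bonded ketone keeps the open form. Heating F9 with 24 under the conditions of step 14 should give 1-(2,6-dihydroxyphenyl)-7-hydroxy-4-(3-hydroxy-3-methylbutoxy)-5-methylisobenzofuran F10 and 26, whose cycloaddition delivers 28 directly.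

Further compounds
F1 | step 14 | methyl (1S)-2-[2,6-bis(methoxymethoxy)-4-(methoxymethoxymethyl)benzoyl]-3-oxo-4-(phenylselanyl)-1-(trimethylsilyloxy)cyclopentane-1-carboxylate | COC(=O)[C@@]1(O[Si](C)(C)C)C(C(=O)c2c(OCOC)cc(COCOC)cc2OCOC)C(=O)C([Se]c2ccccc2)C1
F2 | step 14 | methyl (1S)-2-[2,6-dihydroxy-4-(hydroxymethyl)benzoyl]-1-hydroxy-3-oxo-4-(phenylselanyl)cyclopentane-1-carboxylate (transient) | COC(=O)[C@@]1(O)C(C(=O)c2c(O)cc(CO)cc2O)C(=O)C([Se]c2ccccc2)C1
F3 | step 14 | methyl (1S)-1,8-dihydroxy-6-(hydroxymethyl)-9-oxo-3-(phenylselanyl)-1,2,3,9-tetrahydrocyclopenta[b]chromene-1-carboxylate | COC(=O)[C@@]1(O)c2c(oc3cc(CO)cc(O)c3c2=O)C([Se]c2ccccc2)C1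
F4 | step 14 | methyl (1S)-1,8-dihydroxy-6-(hydroxymethyl)-9-oxo-3-(phenylseleninyl)-1,2,3,9-tetrahydrocyclopenta[b]chromene-1-carboxylate | COC(=O)[C@@]1(O)c2c(oc3cc(CO)cc(O)c3c2=O)C([Se](=O)c2ccccc2)C1
F5 | step 11 | methyl (1S)-2-[2,6-dihydroxy-4-(hydroxymethyl)benzoyl]-1-hydroxy-3-oxocyclopentane-1-carboxylate (transient) | COC(=O)[C@@]1(O)C(C(=O)c2c(O)cc(CO)cc2O)C(=O)CC1
F6 | step 11 | methyl (1S)-1,8-dihydroxy-6-(hydroxymethyl)-9-oxo-1,2,3,9-tetrahydrocyclopenta[b]chromene-1-carboxylate | COC(=O)[C@@]1(O)c2c(oc3cc(CO)cc(O)c3c2=O)CC1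
F7 | step 11 | methyl (1S)-9-oxo-1,8-bis(triethylsilyloxy)-6-[(triethylsilyloxy)methyl]-1,2,3,9-tetrahydrocyclopenta[b]chromene-1-carboxylate | COC(=O)[C@@]1(O[Si](CC)(CC)CC)c2c(oc3cc(CO[Si](CC)(CC)CC)cc(O[Si](CC)(CC)CC)c3c2=O)CC1
F8 | step 11 | methyl (1S)-9-oxo-3-(phenylsulfanyl)-1,8-bis(triethylsilyloxy)-6-[(triethylsilyloxy)methyl]-1,2,3,9-tetrahydrocyclopenta[b]chromene-1-carboxylate | COC(=O)[C@@]1(O[Si](CC)(CC)CC)c2c(oc3cc(CO[Si](CC)(CC)CC)cc(O[Si](CC)(CC)CC)c3c2=O)C(Sc2ccccc2)C1
F9 | step 15 | (2,6-dihydroxyphenyl)[2-hydroxy-6-(hydroxymethyl)-5-(3-hydroxy-3-methylbutoxy)-4-methylphenyl]methanone | O=C(c1c(O)cccc1O)c1c(O)cc(C)c(OCCC(C)(C)O)c1CO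
F10 | step 15 | 1-(2,6-dihydroxyphenyl)-7-hydroxy-4-(3-hydroxy-3-methylbutoxy)-5-methylisobenzofuran (transient) | Cc1cc(O)c2c(-c3c(O)cccc3O)occ2c1OCCC(C)(C)O
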